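## Retrosynthetic overview

1. Sceptrin 32 comes from the all-trans tetraamine 30 (two CH2NH2 arms, two 2-aminoimidazol-4-yl groups) by acylation of both arms with 4-bromo-2-(trichloroacetyl)pyrrole 31.
2. In 30 the imidazole on C1 is bought and aminated at its own C2 (lithiation, azide transfer); the aminoimidazole on C4 is grown from an acetyl group (bromoketone, Boc-guanidine); the CH2N arms come from the C2 ester and the C3 lactone CH2O through azides.
3. The all-trans array comes from base epimerisation of the two carbonyl-bearing carbons C2 and C4 of the all-cis lactone ester 11; C1 and C3 cannot epimerise and carry the absolute configuration.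
4. Feature used: the cyclobutane bond C1–C2 joins the imidazolyl-bearing carbon to a CH2N-bearing carbon. A nitrogen placed between these two atoms turns the ring into a 2-(imidazol-4-yl)pyrrolidine-5-carboxylate whose remaining carbons C4 (carbonyl) and C3 (CH2O) are the α- and β-carbons of a butyrolactone, i.e. the endo adduct of a glycine-imine azomethine ylide and 2(5H)-furanone.
5. Ring order: pyrrolidine by (3+2) cycloaddition (step 3), cyclobutane by deletion of the ring nitrogen (step 4), second aminoimidazole (step 17).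

Key step: step 4

## Remarks

- Locants for the four-membered ring: C1 bears the bought imidazole, C2 the ester-derived carbon, C3 the lactone CH2O carbon, C4 the lactone carbonyl carbon. "Up" is the face of the C1 substituent. Ar = 1-(dimethylsulfamoyl)-1H-imidazol-4-yl, ArN3 = its 2-azido derivative.
- A tert-butyl ester is carried in place of a methyl ester so that the Me2AlCl-mediated aminolysis and the MeMgBr addition touch only the lactone-derived carbonyl.
- The hand of BINAP that gives the drawn enantiomer of 8 is meant; the sense of induction for this imine/butenolide pair is not established.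
- The ketone is reduced for a few steps so that no carbonyl is present during the C2-lithiation of the imidazole. Compounds 17–20 are a mixture of epimers at this temporary carbinol carbon, which step 13 removes.

## Route

Step 1
Reactants: 1 1H-imidazole-4-carbaldehyde; 2 dimethylsulfamoyl chloride
Product: 3 4-formyl-N,N-dimethyl-1H-imidazole-1-sulfonamide
Conditions: Et3N, CH2Cl2, 0 °C → rt
Reagents that add atoms: none
Why: N-sulfonylation of the imidazole should place the sulfamoyl group on the nitrogen remote from the formyl group (the 1,4-isomer), which masks N–H and N3 for the silver catalysis and the oxidative contraction and later directs C2-lithiation.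

Step 2
Reactants: 3 4-formyl-N,N-dimethyl-1H-imidazole-1-sulfonamide; 4 glycine tert-butyl ester hydrochloride
Product: 5 tert-butyl (E)-N-{[1-(dimethylsulfamoyl)-1H-imidazol-4-yl]methylidene}glycinate
Conditions: Et3N, 4 Å MS, CH2Cl2, rt
Reagents that add atoms: none
Why: Schiff base condensation of the aldehyde with the liberated amino ester, driven by removal of water, should give the E-imine that serves as the azomethine ylide precursor.

Step 3
Reactants: 5 tert-butyl (E)-N-{[1-(dimethylsulfamoyl)-1H-imidazol-4-yl]methylidene}glycinate; 6 2(5H)-furanone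
Product: 8 tert-butyl (1R,3S,3aR,6aS)-3-[1-(dimethylsulfamoyl)-1H-imidazol-4-yl]-4-oxohexahydro-1H-furo[3,4-c]pyrrole-1-carboxylate (all-cis), via silver azomethine ylide 7 (not isolated)
Conditions: AgOAc (5 mol %), BINAP (5.5 mol %, enantiomer giving 8), i-Pr2NEt (10 mol %), toluene, −20 °C
Reagents that add atoms: none
Why: Catalytic asymmetric 1,3-dipolar cycloaddition: the N,O-chelated ylide 7 should bond its ester α-carbon to the butenolide β-carbon and its imine carbon to the α-carbon through an endo transition state, which places all four ring hydrogens on one face, while the BINAP-bound silver shields one face of the ylide and so fixes the absolute configuration at C1 and C3.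

Step 4
Reactants: 8 tert-butyl (1R,3S,3aR,6aS)-3-[1-(dimethylsulfamoyl)-1H-imidazol-4-yl]-4-oxohexahydro-1H-furo[3,4-c]pyrrole-1-carboxylate
Product: 11 tert-butyl (1S,5S,6R,7R)-7-[1-(dimethylsulfamoyl)-1H-imidazol-4-yl]-2-oxo-3-oxabicyclo[3.2.0]heptane-6-carboxylate (all-cis), via 1,1-diazene 9 (not isolated), via 1,4-biradical 10 (not isolated)
Conditions: PhI(OAc)2 (2.5 equiv), NH2CO2NH4 (8 equiv), CF3CH2OH, 80 °C
Reagents that add atoms: none
Why: PhI(OAc)2 and the ammonia released from the carbamate should form an iodonitrene that aminates the ring N–H electrophilically, loss of PhI gives the 1,1-diazene 9, and extrusion of N2 leaves the singlet 1,4-biradical 10, whose two termini couple to make the C1–C2 bond. The closest known reaction type is the iodonitrene-mediated contraction of N–H pyrrolidines bearing an α-aryl and an α'-alkoxycarbonyl group to cyclobutanes, which runs with retention. The four-membered ring closes by intramolecular radical–radical recombination, the other three ring bonds being already in place. C1 and C2 should keep the configuration they had in 8, because the biradical is held cisoid by the cis-fused lactone and should couple faster than rotation about C1–C4 or C2–C3. The step needs coupling to win over β-scission of C3–C4 and over dehydrogenation of the amine: the imidazolyl and ester groups stabilise the two radical centres, the lactone ties C3 to C4 so that scission would not release two fragments, and the sulfamoyl group keeps the imidazole N3 from being aminated or oxidised.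

Step 5
Reactants: 11 tert-butyl (1S,5S,6R,7R)-7-[1-(dimethylsulfamoyl)-1H-imidazol-4-yl]-2-oxo-3-oxabicyclo[3.2.0]heptane-6-carboxylate
Product: 12 tert-butyl (1S,5S,6S,7R)-7-[1-(dimethylsulfamoyl)-1H-imidazol-4-yl]-2-oxo-3-oxabicyclo[3.2.0]heptane-6-carboxylate (ester trans to the imidazolyl group and to the lactone CH2)
Conditions: KOtBu (0.3 equiv), t-BuOH/THF, 0 °C → rt
Reagents that add atoms: none
Why: Thermodynamic epimerisation through the ester enolate should invert only C2, moving the ester to the convex face trans to both neighbours, because the lactone α-carbon must stay cis-fused and the ring bonds to C4 lie close to the nodal plane of the enolate π-system, which disfavours retro-Michael ring opening.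

Step 6
Reactants: 12 tert-butyl (1S,5S,6S,7R)-7-[1-(dimethylsulfamoyl)-1H-imidazol-4-yl]-2-oxo-3-oxabicyclo[3.2.0]heptane-6-carboxylate
Product: 13 cyclobutane with C1 Ar (up); C2 CO2tBu (down); C3 CH2OH (up); C4 C(O)N(OMe)Me (up)
Conditions: MeNH(OMe)·HCl, Me2AlCl, CH2Cl2, 0 °C → rt
Reagents that add atoms: N,O-dimethylhydroxylamine hydrochloride, CNOC.Cl
Why: Me2AlCl-mediated aminolysis (Weinreb amidation) should open the strained cis-fused γ-lactone, which is far more electrophilic than the tert-butyl ester, without touching any stereocentre.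

Step 7
Reactants: 13 cyclobutane with C1 Ar (up); C2 CO2tBu (down); C3 CH2OH (up); C4 C(O)N(OMe)Me (up)
Product: 14 cyclobutane with C1 Ar (up); C2 CO2tBu (down); C3 CH2OTBS (up); C4 C(O)N(OMe)Me (up)
Conditions: TBSCl, imidazole, DMF, rt (crude 13 used at once)
Reagents that add atoms: tert-butyldimethylsilyl chloride, CC(C)(C)[Si](C)(C)Cl
Why: Silylation of the primary alcohol should block relactonisation of the cis hydroxy amide.

Step 8
Reactants: 14 cyclobutane with C1 Ar (up); C2 CO2tBu (down); C3 CH2OTBS (up); C4 C(O)N(OMe)Me (up)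
Product: 15 cyclobutane with C1 Ar (up); C2 CO2tBu (down); C3 CH2OTBS (up); C4 acetyl (up)
Conditions: MeMgBr, THF, −20 → 0 °C
Reagents that add atoms: methylmagnesium bromide, C[Mg]Br
Why: Grignard addition to the N-methoxy-N-methylamide should stop at the ketone through the chelated tetrahedral intermediate, the tert-butyl ester being inert at this temperature.

Step 9
Reactants: 15 cyclobutane with C1 Ar (up); C2 CO2tBu (down); C3 CH2OTBS (up); C4 acetyl (up)
Product: 16 all-trans cyclobutane with C1 Ar (up); C2 CO2tBu (down); C3 CH2OTBS (up); C4 acetyl (down)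
Conditions: DBU (0.3 equiv), CH2Cl2, rt
Reagents that add atoms: none
Why: Amine-base epimerisation through the ketone enol(ate) should move the acetyl group from the face it shares with both neighbours to the opposite face, giving the thermodynamically preferred all-trans ring, while the less acidic ester centre is untouched.

Step 10
Reactants: 16 all-trans cyclobutane with C1 Ar (up); C2 CO2tBu (down); C3 CH2OTBS (up); C4 acetyl (down)
Product: 17 all-trans cyclobutane with C1 Ar; C2 CH2OH; C3 CH2OTBS; C4 CH(OH)CH3 (carbinol epimers)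
Conditions: i-Bu2AlH (5 equiv), CH2Cl2, −78 → 0 °C
Reagents that add atoms: none
Why: Hydride reduction should take the tert-butyl ester to the CH2OH arm and the ketone to a carbinol, so that no carbonyl remains for the lithiation; ring stereocentres are not affected.

Step 11
Reactants: 17 all-trans cyclobutane with C1 Ar; C2 CH2OH; C3 CH2OTBS; C4 CH(OH)CH3
Product: 18 all-trans cyclobutane with C1 Ar; C2 CH2OTBS; C3 CH2OTBS; C4 CH(OH)CH3
Conditions: TBSCl (1.1 equiv), imidazole, CH2Cl2, 0 °C
Reagents that add atoms: tert-butyldimethylsilyl chloride, CC(C)(C)[Si](C)(C)Cl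
Why: Silylation should be selective for the primary over the hindered secondary alcohol on steric grounds.

Step 12
Reactants: 18 all-trans cyclobutane with C1 Ar; C2 CH2OTBS; C3 CH2OTBS; C4 CH(OH)CH3
Product: 20 all-trans cyclobutane with C1 ArN3; C2 CH2OTBS; C3 CH2OTBS; C4 CH(OH)CH3, via dilithio species 19 (not isolated)
Conditions: n-BuLi (2.2 equiv), THF, −78 °C; then TsN3, −78 °C → rt
Reagents that add atoms: p-toluenesulfonyl azide, Cc1ccc(cc1)S(=O)(=O)N=[N+]=[N-]
Why: After deprotonation of the alcohol, directed lithiation should occur at imidazole C2, the most acidic C–H (between two nitrogens and next to the sulfamoyl group), and electrophilic azide transfer from tosyl azide then installs the nitrogen of the future 2-amino group.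

Step 13
Reactants: 20 all-trans cyclobutane with C1 ArN3; C2 CH2OTBS; C3 CH2OTBS; C4 CH(OH)CH3
Product: 21 all-trans cyclobutane with C1 ArN3; C2 CH2OTBS; C3 CH2OTBS; C4 acetyl
Conditions: Dess–Martin periodinane, CH2Cl2, rt
Reagents that add atoms: none
Why: Dess–Martin oxidation of the secondary alcohol should restore the methyl ketone under non-basic conditions and remove the temporary stereocentre.

Step 14
Reactants: 21 all-trans cyclobutane with C1 ArN3; C2 CH2OTBS; C3 CH2OTBS; C4 acetyl
Product: 22 all-trans cyclobutane with C1 ArN3; C2 CH2OH; C3 CH2OH; C4 acetyl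
Conditions: HF·pyridine, THF/pyridine, 0 °C → rt
Reagents that add atoms: none
Why: Fluoride-driven Si–O cleavage should free both primary alcohols; the trans-1,2 relationship to the ketone excludes a fused lactol, and a bridged lactol across the cis-1,3 positions would be strained and reversible.

Step 15
Reactants: 22 all-trans cyclobutane with C1 ArN3; C2 CH2OH; C3 CH2OH; C4 acetyl
Product: 24 all-trans cyclobutane with C1 ArN3; C2 CH2N3; C3 CH2N3; C4 acetyl, via dimesylate 23 (not isolated)
Conditions: MsCl (2.4 equiv), Et3N, CH2Cl2, 0 °C; then NaN3 (4 equiv), DMF, 60 °C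
Reagents that add atoms: sodium azide, [Na+].[N-]=[N+]=[N-]
Why: Sulfonate formation and SN2 displacement at two primary carbons by the weakly basic azide ion should install both nitrogen atoms of the side arms before the base-sensitive bromoketone exists.

Step 16
Reactants: 24 all-trans cyclobutane with C1 ArN3; C2 CH2N3; C3 CH2N3; C4 acetyl
Product: 26 all-trans cyclobutane with C1 ArN3; C2 CH2N3; C3 CH2N3; C4 C(O)CH2Br, via silyl enol ether 25 (not isolated)
Conditions: Me3SiCl, LiN(SiMe3)2, THF, −78 °C (internal quench); then NBS, THF, −78 → 0 °C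
Reagents that add atoms: N-bromosuccinimide, O=C1CCC(=O)N1Br
Why: Kinetic deprotonation should occur at the methyl group, not at the hindered ring methine, and electrophilic bromination of the trapped silyl enol ether gives the bromomethyl ketone.

Step 17
Reactants: 26 all-trans cyclobutane with C1 ArN3; C2 CH2N3; C3 CH2N3; C4 C(O)CH2Br; 27 N-Boc-guanidine
Product: 28 all-trans cyclobutane with C1 ArN3; C2 CH2N3; C3 CH2N3; C4 2-amino-1-Boc-imidazol-4-yl
Conditions: DMF, rt (3 equiv of 27)
Reagents that add atoms: none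
Why: Cyclocondensation of an α-bromoketone with a mono-acylated guanidine (N-alkylation, ring closure onto the ketone, dehydration) should build the second 2-aminoimidazole ring on C4, the excess guanidine taking up HBr.

Step 18
Reactants: 28 all-trans cyclobutane with C1 ArN3; C2 CH2N3; C3 CH2N3; C4 2-amino-1-Boc-imidazol-4-yl
Product: 30 (1R,2R,3S,4S)-1,2-bis(aminomethyl)-3,4-bis(2-amino-1H-imidazol-4-yl)cyclobutane tetrahydrochloride, via triamine 29 (not isolated)
Conditions: H2 (1 atm), Pd/C, MeOH, rt; filter, concentrate; then 4 M aq HCl, 80 °C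
Reagents that add atoms: hydrogen chloride, Cl
Why: Catalytic hydrogenation should reduce the aryl azide and both alkyl azides to amines, and acid hydrolysis then removes the Boc group (also if it has migrated to a side-arm amine) and the dimethylsulfamoyl group from the two protonated, acid-stable aminoimidazoles.

Step 19
Reactants: 30 (1R,2R,3S,4S)-1,2-bis(aminomethyl)-3,4-bis(2-amino-1H-imidazol-4-yl)cyclobutane tetrahydrochloride; 31 4-bromo-2-(trichloroacetyl)-1H-pyrrole
Product: 32 sceptrin (N,N'-{[(1R,2R,3S,4S)-3,4-bis(2-amino-1H-imidazol-4-yl)cyclobutane-1,2-diyl]bis(methylene)}bis(4-bromo-1H-pyrrole-2-carboxamide), free base)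
Conditions: 31 (2.1 equiv), i-Pr2NEt (5 equiv), DMF, rt
Reagents that add atoms: 4-bromo-2-(trichloroacetyl)-1H-pyrrole (the second equivalent of 31), O=C(c1cc(Br)c[nH]1)C(Cl)(Cl)Cl
Why: Haloform-type acyl transfer from the trichloromethyl ketone should let one molecule of 31 acylate each of the two primary alkylamines, which are far more nucleophilic than the amidine-like 2-aminoimidazoles, with release of one chloroform per amide formed.

## Compound list

1 | 1H-imidazole-4-carbaldehyde | O=Cc1c[nH]cn1 | starting material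
2 | dimethylsulfamoyl chloride | CN(C)S(=O)(=O)Cl | starting material
3 | 4-formyl-N,N-dimethyl-1H-imidazole-1-sulfonamide | CN(C)S(=O)(=O)n1cnc(C=O)c1 | intermediate
4 | glycine tert-butyl ester hydrochloride | CC(C)(C)OC(=O)CN.Cl | starting material
5 | tert-butyl (E)-N-{[1-(dimethylsulfamoyl)-1H-imidazol-4-yl]methylidene}glycinate | CN(C)S(=O)(=O)n1cnc(/C=N/CC(=O)OC(C)(C)C)c1 | intermediate
6 | 2(5H)-furanone | O=C1OCC=C1 | starting material
7 | silver azomethine ylide (silver enolate of 5, phosphine ligand omitted) | CN(C)S(=O)(=O)n1cnc(/C=N/C=C(O[Ag])OC(C)(C)C)c1 | intermediate (not isolated)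
8 | tert-butyl (1R,3S,3aR,6aS)-3-[1-(dimethylsulfamoyl)-1H-imidazol-4-yl]-4-oxohexahydro-1H-furo[3,4-c]pyrrole-1-carboxylate (all-cis) | CN(C)S(=O)(=O)n1cnc(c1)[C@H]2N[C@@H](C(=O)OC(C)(C)C)[C@@H](CO3)[C@H]2C3=O | intermediate
9 | 1,1-diazene (N-nitrene) of 8 | CN(C)S(=O)(=O)n1cnc(c1)[C@H]2[N+](=[N-])[C@@H](C(=O)OC(C)(C)C)[C@@H](CO3)[C@H]2C3=O | intermediate (not isolated)
10 | 1,4-biradical (radical centres at C1 and C2, lactone intact) | CN(C)S(=O)(=O)n1cnc(c1)[CH][C@@H]2C(=O)OC[C@@H]2[CH]C(=O)OC(C)(C)C | intermediate (not isolated)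
11 | tert-butyl (1S,5S,6R,7R)-7-[1-(dimethylsulfamoyl)-1H-imidazol-4-yl]-2-oxo-3-oxabicyclo[3.2.0]heptane-6-carboxylate (all-cis) | CN(C)S(=O)(=O)n1cnc(c1)[C@H]2[C@@H](C(=O)OC(C)(C)C)[C@@H](CO3)[C@H]2C3=O | intermediate
12 | tert-butyl (1S,5S,6S,7R)-7-[1-(dimethylsulfamoyl)-1H-imidazol-4-yl]-2-oxo-3-oxabicyclo[3.2.0]heptane-6-carboxylate (C2 epimer of 11) | CN(C)S(=O)(=O)n1cnc(c1)[C@H]2[C@H](C(=O)OC(C)(C)C)[C@@H](CO3)[C@H]2C3=O | intermediate
13 | cyclobutane: C1 Ar (up), C2 CO2tBu (down), C3 CH2OH (up), C4 C(O)N(OMe)Me (up) | CN(C)S(=O)(=O)n1cnc(c1)[C@H]2[C@H](C(=O)OC(C)(C)C)[C@@H](CO)[C@H]2C(=O)N(C)OC | intermediate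
14 | cyclobutane: C1 Ar (up), C2 CO2tBu (down), C3 CH2OTBS (up), C4 C(O)N(OMe)Me (up) | CN(C)S(=O)(=O)n1cnc(c1)[C@H]2[C@H](C(=O)OC(C)(C)C)[C@@H](CO[Si](C)(C)C(C)(C)C)[C@H]2C(=O)N(C)OC | intermediate
15 | cyclobutane: C1 Ar (up), C2 CO2tBu (down), C3 CH2OTBS (up), C4 acetyl (up) | CN(C)S(=O)(=O)n1cnc(c1)[C@H]2[C@H](C(=O)OC(C)(C)C)[C@@H](CO[Si](C)(C)C(C)(C)C)[C@H]2C(C)=O | intermediate
16 | all-trans cyclobutane: C1 Ar (up), C2 CO2tBu (down), C3 CH2OTBS (up), C4 acetyl (down) | CN(C)S(=O)(=O)n1cnc(c1)[C@H]2[C@H](C(=O)OC(C)(C)C)[C@@H](CO[Si](C)(C)C(C)(C)C)[C@@H]2C(C)=O | intermediate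
17 | all-trans cyclobutane: C1 Ar, C2 CH2OH, C3 CH2OTBS, C4 CH(OH)CH3 (carbinol epimers) | CN(C)S(=O)(=O)n1cnc(c1)[C@H]2[C@H](CO)[C@@H](CO[Si](C)(C)C(C)(C)C)[C@@H]2C(C)O | intermediate
18 | all-trans cyclobutane: C1 Ar, C2 CH2OTBS, C3 CH2OTBS, C4 CH(OH)CH3 (carbinol epimers) | CN(C)S(=O)(=O)n1cnc(c1)[C@H]2[C@H](CO[Si](C)(C)C(C)(C)C)[C@@H](CO[Si](C)(C)C(C)(C)C)[C@@H]2C(C)O | intermediate
19 | dilithio species of 18 (O-lithiated carbinol, 2-lithioimidazole) | CN(C)S(=O)(=O)n1c([Li])nc(c1)[C@H]2[C@H](CO[Si](C)(C)C(C)(C)C)[C@@H](CO[Si](C)(C)C(C)(C)C)[C@@H]2C(C)O[Li] | intermediate (not isolated)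
20 | all-trans cyclobutane: C1 ArN3, C2 CH2OTBS, C3 CH2OTBS, C4 CH(OH)CH3 (carbinol epimers) | CN(C)S(=O)(=O)n1c(N=[N+]=[N-])nc(c1)[C@H]2[C@H](CO[Si](C)(C)C(C)(C)C)[C@@H](CO[Si](C)(C)C(C)(C)C)[C@@H]2C(C)O | intermediate
21 | all-trans cyclobutane: C1 ArN3, C2 CH2OTBS, C3 CH2OTBS, C4 acetyl | CN(C)S(=O)(=O)n1c(N=[N+]=[N-])nc(c1)[C@H]2[C@H](CO[Si](C)(C)C(C)(C)C)[C@@H](CO[Si](C)(C)C(C)(C)C)[C@@H]2C(C)=O | intermediate
22 | all-trans cyclobutane: C1 ArN3, C2 CH2OH, C3 CH2OH, C4 acetyl | CN(C)S(=O)(=O)n1c(N=[N+]=[N-])nc(c1)[C@H]2[C@H](CO)[C@@H](CO)[C@@H]2C(C)=O | intermediate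
23 | dimesylate of 22 | CN(C)S(=O)(=O)n1c(N=[N+]=[N-])nc(c1)[C@H]2[C@H](COS(C)(=O)=O)[C@@H](COS(C)(=O)=O)[C@@H]2C(C)=O | intermediate (not isolated)
24 | all-trans cyclobutane: C1 ArN3, C2 CH2N3, C3 CH2N3, C4 acetyl | CN(C)S(=O)(=O)n1c(N=[N+]=[N-])nc(c1)[C@H]2[C@H](CN=[N+]=[N-])[C@@H](CN=[N+]=[N-])[C@@H]2C(C)=O | intermediate
25 | trimethylsilyl enol ether of 24 (terminal enol ether) | CN(C)S(=O)(=O)n1c(N=[N+]=[N-])nc(c1)[C@H]2[C@H](CN=[N+]=[N-])[C@@H](CN=[N+]=[N-])[C@@H]2C(=C)O[Si](C)(C)C | intermediate (not isolated)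
26 | all-trans cyclobutane: C1 ArN3, C2 CH2N3, C3 CH2N3, C4 C(O)CH2Br | CN(C)S(=O)(=O)n1c(N=[N+]=[N-])nc(c1)[C@H]2[C@H](CN=[N+]=[N-])[C@@H](CN=[N+]=[N-])[C@@H]2C(=O)CBr | intermediate
27 | N-Boc-guanidine (tert-butyl N-carbamimidoylcarbamate) | CC(C)(C)OC(=O)NC(N)=N | starting material
28 | all-trans cyclobutane: C1 ArN3, C2 CH2N3, C3 CH2N3, C4 2-amino-1-(tert-butoxycarbonyl)imidazol-4-yl | CN(C)S(=O)(=O)n1c(N=[N+]=[N-])nc(c1)[C@H]2[C@H](CN=[N+]=[N-])[C@@H](CN=[N+]=[N-])[C@@H]2c3cn(C(=O)OC(C)(C)C)c(N)n3 | intermediate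
29 | all-trans cyclobutane: C1 2-amino-1-(dimethylsulfamoyl)imidazol-4-yl, C2 CH2NH2, C3 CH2NH2, C4 2-amino-1-Boc-imidazol-4-yl | CN(C)S(=O)(=O)n1c(N)nc(c1)[C@H]2[C@H](CN)[C@@H](CN)[C@@H]2c3cn(C(=O)OC(C)(C)C)c(N)n3 | intermediate (not isolated)
30 | (1R,2R,3S,4S)-1,2-bis(aminomethyl)-3,4-bis(2-amino-1H-imidazol-4-yl)cyclobutane tetrahydrochloride | Nc1ncc([C@H]2[C@H](CN)[C@@H](CN)[C@@H]2c2cnc(N)[nH]2)[nH]1.Cl.Cl.Cl.Cl | intermediate
31 | 4-bromo-2-(trichloroacetyl)-1H-pyrrole | O=C(c1cc(Br)c[nH]1)C(Cl)(Cl)Cl | starting material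
32 | sceptrin (free base) | Nc1ncc([C@H]2[C@H](CNC(=O)c3cc(Br)c[nH]3)[C@@H](CNC(=O)c3cc(Br)c[nH]3)[C@@H]2c2cnc(N)[nH]2)[nH]1 | target

## Step count and risk

Total step count: 19. Longest linear sequence: 19 steps (1 to 32); every other building block is bought.

Steps most likely to fail:

Step 4. Recombination of the biradical to the crowded all-cis ring may be slow, so that β-scission of the C3–C4 bond or dehydrogenation of the amine takes over. Fallback, setting out from 8 and returning at 12: the pyrrolidine is first epimerised at its ester-bearing carbon (DBU, toluene, 60 °C, or catalytic KOtBu) to the trans-ester pyrrolidine F1, in which the ester has left the concave face. F1 is then contracted with the same PhI(OAc)2/NH2CO2NH4 system. With retention this should give 12 directly, through a less congested ring closure, and step 5 is dropped.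

Step 16. Regiocontrol of enolisation may be lost (ring methine against methyl), or the enolate may add to an azide before it is silylated. Fallback, setting out from 24 and returning at 28: the ketone is oxidised through its enol under acidic conditions with PhI(OH)OTs in MeCN at 60 °C to the α-tosyloxy ketone F2. Substitution of the iodonium intermediate by tosylate is feasible only at the primary carbon, which should direct the reaction to the methyl side. F2 is condensed with N-Boc-guanidine 27 in DMF in place of the bromoketone, giving 28 without any strong base.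

Step 3. Turnover may be low, or endo and facial selectivity may erode with the weakly activated butenolide, leaving material of insufficient enantiomeric purity. Fallback, setting out from 5 and 6 and returning at 8: the cycloaddition is run without the chiral ligand (AgOAc, Et3N, toluene, rt) to the racemic endo adduct F3. F3 is resolved by crystallising the O,O'-dibenzoyltartrate salt of 8 F4 from EtOH/EtOAc (the enantiomer of the acid is selected so that this salt is the less soluble one), and 8 is released with aq NaHCO3.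

Further compounds
F1 | step 4 | tert-butyl (1S,3S,3aR,6aS)-3-[1-(dimethylsulfamoyl)-1H-imidazol-4-yl]-4-oxohexahydro-1H-furo[3,4-c]pyrrole-1-carboxylate (ester trans to imidazolyl and lactone) | CN(C)S(=O)(=O)n1cnc(c1)[C@H]2N[C@H](C(=O)OC(C)(C)C)[C@@H](CO3)[C@H]2C3=O
F2 | step 16 | all-trans cyclobutane: C1 ArN3, C2 CH2N3, C3 CH2N3, C4 C(O)CH2OTs | CN(C)S(=O)(=O)n1c(N=[N+]=[N-])nc(c1)[C@H]2[C@H](CN=[N+]=[N-])[C@@H](CN=[N+]=[N-])[C@@H]2C(=O)COS(=O)(=O)c3ccc(C)cc3
F3 | step 3 | racemic all-cis adduct (8 together with its enantiomer) | CN(C)S(=O)(=O)n1cnc(c1)[C@H]2N[C@@H](C(=O)OC(C)(C)C)[C@@H](CO3)[C@H]2C3=O.CN(C)S(=O)(=O)n1cnc(c1)[C@@H]2N[C@H](C(=O)OC(C)(C)C)[C@H](CO3)[C@@H]2C3=O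
F4 | step 3 | O,O'-dibenzoyltartrate salt of 8 (the structure does not show the hand of the acid) | CN(C)S(=O)(=O)n1cnc(c1)[C@H]2N[C@@H](C(=O)OC(C)(C)C)[C@@H](CO3)[C@H]2C3=O.OC(=O)C(OC(=O)c1ccccc1)C(OC(=O)c1ccccc1)C(=O)O
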